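**Retrosynthetic overview**

1. Feature: ring B (cyclopentanone) and ring C (γ-lactone) share the CH–C(CH3) bond. The spiro carbon of ring B carries two acyl carbons (the ring-B ketone and the ring-A lactone C=O) and a CH2 that leads to the fusion CH, so it is read as the central carbon of a malonate bearing a nucleophilic CH2.
2. Ring A (δ-lactone) is cut at its acyl–O bond and at the CH(isopropenyl)–CH(O) bond: lactonisation of a hydroxy ester obtained by a carbonyl-ene reaction of a prenyl group on the spiro carbon with 3-methyl-2-oxobutanal.
3. Ring B is cut at CH2–CH(fusion) and at C(CH3)–C(=O): the zinc reagent of dimethyl 2-(iodomethyl)-2-prenylmalonate plus 3,5,5-trimethylfuran-2(5H)-one, joined by copper-catalysed asymmetric conjugate addition and Dieckmann closure in one flask.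
4. Fragments: the malonate is alkylated twice (prenyl bromide, CH2I2); the butenolide is made by ring-closing metathesis of 2-methylbut-3-en-2-yl methacrylate, which fixes the position of the methyl group through the starting materials.
5. Ring order: C (butenolide), then B (key step), then A (last step).

Key step: step 5

Remark: the sense of induction of the chiral ligands in steps 5 and 7 on these substrates cannot be fixed in advance; in step 5 the ligand enantiomer is the one found by trial to deliver 14; in step 7 the antipode named is provisional, and the mirror-image ligand is used if a trial shows the opposite sense.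

**Route**

Step 1
Reactants: 1 dimethyl propanedioate; 2 1-bromo-3-methylbut-2-ene
Product: 4 dimethyl 2-(3-methylbut-2-enyl)propanedioate, via sodium malonate enolate 3 (not isolated)
Conditions: NaH (1.0 equiv), 1 (1.5 equiv), THF, 0 °C; then 2, 0 → 20 °C
Reagents that add atoms: none
Why: Malonate alkylation (SN2) of the sodium enolate by an allylic bromide, with the excess of 1 holding back double prenylation; no stereocentre is formed.

Step 2
Reactants: 4 dimethyl 2-(3-methylbut-2-enyl)propanedioate
Product: 6 dimethyl 2-(iodomethyl)-2-(3-methylbut-2-enyl)propanedioate, via sodium prenylmalonate enolate 5 (not isolated)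
Conditions: NaH, THF, 0 °C; then CH2I2 (5 equiv), reflux
Reagents that add atoms: diiodomethane ICI
Why: SN2 alkylation of the tertiary malonate enolate by excess diiodomethane should stop at the iodomethyl stage, because the product is a neopentyl-type iodide that resists a second substitution; no stereocentre is formed.

Step 3
Reactants: 7 2-methylbut-3-en-2-ol; 8 2-methylprop-2-enoyl chloride
Product: 10 2-methylbut-3-en-2-yl 2-methylprop-2-enoate, via lithium alkoxide 9 (not isolated)
Conditions: n-BuLi, THF, −78 °C; then 8, −78 → 0 °C
Reagents that add atoms: none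
Why: O-Acylation of the preformed lithium tert-alkoxide by the acid chloride (nucleophilic acyl substitution) is the dependable way to esterify a hindered tertiary allylic alcohol; no stereocentre is formed.

Step 4
Reactants: 10 2-methylbut-3-en-2-yl 2-methylprop-2-enoate
Product: 11 3,5,5-trimethylfuran-2(5H)-one
Conditions: second-generation Grubbs catalyst RuCl2(=CHPh)(PCy3)(H2IMes) (5 mol %), toluene, 80 °C
Reagents that add atoms: none
Why: Ring-closing olefin metathesis of an allylic methacrylate to an α-methylbutenolide, helped by the gem-dimethyl group and driven by loss of ethene, places the methyl group unambiguously next to the carbonyl; no stereocentre is formed.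

Step 5
Reactants: 6 dimethyl 2-(iodomethyl)-2-(3-methylbut-2-enyl)propanedioate; 11 3,5,5-trimethylfuran-2(5H)-one
Product: 14 methyl (3aS,5R,6aS)-1,1,3a-trimethyl-5-(3-methylbut-2-enyl)-3,4-dioxohexahydro-1H-cyclopenta[c]furan-5-carboxylate, via alkylzinc iodide 12 (not isolated), via zinc lactone enolate 13 (not isolated)
Conditions: Zn dust, LiCl, THF, 40 °C (cat. BrCH2CH2Br, Me3SiCl); then 11, Cu(OTf)2 (5 mol %), O,O'-(1,1'-binaphthyl-2,2'-diyl)-N,N-bis(1-phenylethyl)phosphoramidite (10 mol %; axis and amine of unlike configuration, enantiomer giving (S)-13), toluene/THF, −30 → 20 °C; pH 7 buffer, 0 °C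
Reagents that add atoms: none
Why: Proposed new method: zinc inserts into the C–I bond of 6 to give the ester homoenolate 12 (no β-hydrogen, no β-leaving group, and diester carbonyls that should not undergo the cyclopropanolate acyl shift of ketone homoenolates), transmetalation to the monovalent copper–phosphoramidite complex and 1,4-addition place its CH2 on the β-carbon of 11, and the zinc enolate 13 attacks one malonate ester and expels methoxide. The closest known reaction types are the copper/phosphoramidite-catalysed conjugate addition of organozinc reagents to unsaturated lactones, the copper-mediated conjugate addition of zinc ester homoenolates and the trapping of conjugate-addition zinc enolates by a tethered ester (Michael–Dieckmann annulation); what is new is their union with an alkylzinc iodide on an α-methyl butenolide. Ring B closes by 5-exo-trig acyl substitution of the tertiary enolate carbon on an ester carbon five atoms away. The fusion CH (S) is set by the ligand, which selects one enantiotopic face of the flat achiral butenolide, and the angular C–CH3 carbon (S) follows from it because a bicyclo[3.3.0] ring system can only close cis. The spiro carbon (R) is set by which diastereotopic ester is attacked: the ester that remains is expected on the concave face, where it can stay bound to the zinc on the enolate oxygen, and the bulkier prenyl CH2 on the convex face away from the inner methyl of the CMe2 group. The step needs 1,4- over 1,2-addition (copper catalysis, low carbonyl reactivity of RZnI) and acylation of the enolate before protonation (two esters held beside it, aprotic medium), and since the new ketone lies between two quaternary carbons and cannot be stabilised as an enolate, the poorly nucleophilic zinc methoxide and a cold pH 7 quench are relied on to prevent retro-Claisen opening.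

Step 6
Reactants: 15 3-methylbutan-2-one
Product: 16 3-methyl-2-oxobutanal
Conditions: SeO2 (1.0 equiv), 1,4-dioxane, H2O (cat.), reflux; distil from P2O5 before use
Reagents that add atoms: selenium dioxide O=[Se]=O
Why: Riley oxidation of a methyl ketone by SeO2 converts the CH3 next to the carbonyl into the aldehyde, the hindered methine on the other side having no second hydrogen to lose; no stereocentre is formed.

Step 7
Reactants: 14 methyl (3aS,5R,6aS)-1,1,3a-trimethyl-5-(3-methylbut-2-enyl)-3,4-dioxohexahydro-1H-cyclopenta[c]furan-5-carboxylate; 16 3-methyl-2-oxobutanal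
Product: 17 methyl (3aS,5R,6aS)-5-[(2S,3S)-3-hydroxy-5-methyl-4-oxo-2-(prop-1-en-2-yl)hexyl]-1,1,3a-trimethyl-3,4-dioxohexahydro-1H-cyclopenta[c]furan-5-carboxylate
Conditions: Cu(OTf)2 (10 mol %), 2,2'-(propane-2,2-diyl)bis[(4S)-4-tert-butyl-4,5-dihydrooxazole] (11 mol %), 16 (1.1 equiv), CH2Cl2, 4 Å MS, −20 → 0 °C
Reagents that add atoms: none
Why: Lewis-acid-catalysed carbonyl-ene reaction in which the divalent copper bis(oxazoline) complex chelates the 1,2-dicarbonyl unit of 16, so that the aldehyde carbon bonds to the less substituted carbon of the prenyl alkene with hydrogen transfer from a methyl group (giving the isopropenyl group); the ligand shields one aldehyde face and sets the carbinol centre (S), the exo transition state typical of chelated glyoxylate-type enophiles places hydroxyl and isopropenyl syn along the CH2–CH–CH(OH)–C(=O) chain and thereby sets the allylic centre (S), and only a slight excess of 16 is used so that the new 1,1-disubstituted alkene does not react a second time.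

Step 8
Reactants: 17 methyl (3aS,5R,6aS)-5-[(2S,3S)-3-hydroxy-5-methyl-4-oxo-2-(prop-1-en-2-yl)hexyl]-1,1,3a-trimethyl-3,4-dioxohexahydro-1H-cyclopenta[c]furan-5-carboxylate
Product: 18 CNP0216954.1, the spiro compound in which C5 of the (3aS,5R,6aS)-1,1,3a-trimethyl-3,4-dioxohexahydro-1H-cyclopenta[c]furan unit is C3' of a (5'S,6'S)-6'-(2-methylpropanoyl)-5'-(prop-1-en-2-yl)oxan-2'-one
Conditions: PPTS (0.2 equiv), toluene, 5 Å MS, 70 °C
Reagents that add atoms: none
Why: Acid-catalysed intramolecular transesterification (lactonisation) of the δ-hydroxy ester closes the six-membered ring A, favoured by the quaternary spiro carbon (Thorpe–Ingold effect) and driven by uptake of methanol on the sieves; no stereocentre is formed, and the mild acid is chosen so that the cis-disposed CH next to the isobutyryl ketone, which could epimerise through its enol, stays untouched.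

**Compound list**

1 | dimethyl propanedioate | COC(=O)CC(=O)OC | starting material
2 | 1-bromo-3-methylbut-2-ene | CC(C)=CCBr | starting material
3 | sodium enolate of dimethyl propanedioate | [Na+].COC(=O)[CH-]C(=O)OC | intermediate
4 | dimethyl 2-(3-methylbut-2-enyl)propanedioate | COC(=O)C(CC=C(C)C)C(=O)OC | intermediate
5 | sodium enolate of dimethyl 2-(3-methylbut-2-enyl)propanedioate | [Na+].COC(=O)[C-](CC=C(C)C)C(=O)OC | intermediate
6 | dimethyl 2-(iodomethyl)-2-(3-methylbut-2-enyl)propanedioate | COC(=O)C(CI)(CC=C(C)C)C(=O)OC | intermediate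
7 | 2-methylbut-3-en-2-ol | CC(C)(O)C=C | starting material
8 | 2-methylprop-2-enoyl chloride | CC(=C)C(Cl)=O | starting material
9 | lithium 2-methylbut-3-en-2-olate | [Li+].CC(C)([O-])C=C | intermediate
10 | 2-methylbut-3-en-2-yl 2-methylprop-2-enoate | C=CC(C)(C)OC(=O)C(C)=C | intermediate
11 | 3,5,5-trimethylfuran-2(5H)-one | CC1=CC(C)(C)OC1=O | intermediate
12 | [2,2-bis(methoxycarbonyl)-5-methylhex-4-enyl]zinc iodide | COC(=O)C(C[Zn]I)(CC=C(C)C)C(=O)OC | intermediate
13 | iodozinc enolate of the (S)-conjugate adduct (lactone C=C(O–ZnI), malonate still open) | COC(=O)C(CC=C(C)C)(C[C@@H]1C(C)(C)OC(O[Zn]I)=C1C)C(=O)OC | intermediate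
14 | methyl (3aS,5R,6aS)-1,1,3a-trimethyl-5-(3-methylbut-2-enyl)-3,4-dioxohexahydro-1H-cyclopenta[c]furan-5-carboxylate | CC(C)=CC[C@]1(C[C@@H]2C(C)(C)OC(=O)[C@]2(C)C1=O)C(=O)OC | intermediate
15 | 3-methylbutan-2-one | CC(C)C(C)=O | starting material
16 | 3-methyl-2-oxobutanal | CC(C)C(=O)C=O | intermediate
17 | methyl (3aS,5R,6aS)-5-[(2S,3S)-3-hydroxy-5-methyl-4-oxo-2-(prop-1-en-2-yl)hexyl]-1,1,3a-trimethyl-3,4-dioxohexahydro-1H-cyclopenta[c]furan-5-carboxylate | C=C(C)[C@@H]([C@H](O)C(=O)C(C)C)C[C@]1(C[C@@H]2C(C)(C)OC(=O)[C@]2(C)C1=O)C(=O)OC | intermediate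
18 | CNP0216954.1 (spiro δ-lactone on the bicyclic ketolactone) | C=C(C)[C@@H]1C[C@]2(C[C@@H]3C(C)(C)OC(=O)[C@]3(C)C2=O)C(=O)O[C@@H]1C(=O)C(C)C | target

**Step count and risks**

Total steps: 8. Longest linear sequence: 5 (steps 1, 2, 5, 7, 8).

Step 5 is the step that carries the label.
- Process at risk: the alkylzinc/copper species may fail to add to the hindered α-methyl butenolide with its quaternary neighbour; the ligand may differentiate the two faces poorly; ring closure may take the other ester; the homoenolate may rearrange by acyl shift before it adds.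
- Fallback (known chemistry), setting out from 6 and 11 and returning at 14: iodide 6 is added to 11 by a reductive radical conjugate addition (Zn dust, copper iodide CuI, EtOH/H2O, ultrasound). This should give the racemic saturated lactone dimethyl 2-(3-methylbut-2-enyl)-2-[(2,2,4-trimethyl-5-oxooxolan-3-yl)methyl]propanedioate F1. LiHMDS in THF at −78 °C then forms the lactone enolate, which closes ring B by Dieckmann condensation to the racemate of 14. Preparative HPLC on a chiral stationary phase separates 14 from its mirror image, methyl (3aR,5S,6aR)-1,1,3a-trimethyl-5-(3-methylbut-2-enyl)-3,4-dioxohexahydro-1H-cyclopenta[c]furan-5-carboxylate F2. A spiro epimer, if formed, is removed on silica.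

Step 7.
- Process at risk: weak control of the aldehyde face and of the syn/anti sense by the catalyst in the presence of the chelating keto ester core, and a second ene reaction at the new isopropenyl group.
- Fallback, setting out from 14 and returning at 17: the ene reaction is replaced by an allylboration through a closed chair transition state. Allylic oxidation of the prenyl group of 14 at its (E)-methyl group (SeO2 cat., t-BuOOH, CH2Cl2) gives methyl (3aS,5R,6aS)-5-[(2E)-4-hydroxy-3-methylbut-2-enyl]-1,1,3a-trimethyl-3,4-dioxohexahydro-1H-cyclopenta[c]furan-5-carboxylate F3. Borylation of the allylic alcohol with bis(pinacolato)diboron and the divalent palladium salt Pd(MeCN)4(BF4)2 (DMSO/MeOH) gives the linear (E)-allylboronate methyl (3aS,5R,6aS)-1,1,3a-trimethyl-5-[(2E)-3-methyl-4-(4,4,5,5-tetramethyl-1,3,2-dioxaborolan-2-yl)but-2-enyl]-3,4-dioxohexahydro-1H-cyclopenta[c]furan-5-carboxylate F4. Its addition to the aldehyde of 16 under (S)-3,3'-bis(2,4,6-triisopropylphenyl)-1,1'-binaphthyl-2,2'-diyl hydrogen phosphate (toluene, −30 °C) should deliver, after hydrolysis of the borate, 17. The (E) geometry fixes the same relative configuration as the ene route, and the phosphoric acid fixes the aldehyde face.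

Step 8.
- Process at risk: slow acyl transfer at the neopentyl-like methyl ester, so that the acid has time to shift the α-ketol through its enediol or to epimerise the CH next to the ketone.
- Fallback, setting out from 2 and returning at 18: the spectator ester is made an active ester from the start. Commercially available bis(2,2,2-trifluoroethyl) propanedioate (O=C(CC(=O)OCC(F)(F)F)OCC(F)(F)F) is alkylated with 2 as in step 1 to give bis(2,2,2-trifluoroethyl) 2-(3-methylbut-2-enyl)propanedioate F5, and with CH2I2 as in step 2 to give bis(2,2,2-trifluoroethyl) 2-(iodomethyl)-2-(3-methylbut-2-enyl)propanedioate F6. The conditions of step 5 with 11 should give 2,2,2-trifluoroethyl (3aS,5R,6aS)-1,1,3a-trimethyl-5-(3-methylbut-2-enyl)-3,4-dioxohexahydro-1H-cyclopenta[c]furan-5-carboxylate F7. The conditions of step 7 with 16 should give 2,2,2-trifluoroethyl (3aS,5R,6aS)-5-[(2S,3S)-3-hydroxy-5-methyl-4-oxo-2-(prop-1-en-2-yl)hexyl]-1,1,3a-trimethyl-3,4-dioxohexahydro-1H-cyclopenta[c]furan-5-carboxylate F8. F8 is expected to lactonise to 18 under neutral conditions (2-hydroxypyridine cat., toluene, 40 °C) without acid.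

**Further compounds**

F1 | step 5 | dimethyl 2-(3-methylbut-2-enyl)-2-[(2,2,4-trimethyl-5-oxooxolan-3-yl)methyl]propanedioate (racemic) | COC(=O)C(CC=C(C)C)(CC1C(C)C(=O)OC1(C)C)C(=O)OC
F2 | step 5 | methyl (3aR,5S,6aR)-1,1,3a-trimethyl-5-(3-methylbut-2-enyl)-3,4-dioxohexahydro-1H-cyclopenta[c]furan-5-carboxylate | CC(C)=CC[C@@]1(C[C@H]2C(C)(C)OC(=O)[C@@]2(C)C1=O)C(=O)OC
F3 | step 7 | methyl (3aS,5R,6aS)-5-[(2E)-4-hydroxy-3-methylbut-2-enyl]-1,1,3a-trimethyl-3,4-dioxohexahydro-1H-cyclopenta[c]furan-5-carboxylate | OC/C(C)=C/C[C@]1(C[C@@H]2C(C)(C)OC(=O)[C@]2(C)C1=O)C(=O)OC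
F4 | step 7 | methyl (3aS,5R,6aS)-1,1,3a-trimethyl-5-[(2E)-3-methyl-4-(4,4,5,5-tetramethyl-1,3,2-dioxaborolan-2-yl)but-2-enyl]-3,4-dioxohexahydro-1H-cyclopenta[c]furan-5-carboxylate | CC1(C)OB(C/C(C)=C/C[C@]2(C[C@@H]3C(C)(C)OC(=O)[C@]3(C)C2=O)C(=O)OC)OC1(C)C
F5 | step 8 | bis(2,2,2-trifluoroethyl) 2-(3-methylbut-2-enyl)propanedioate | CC(C)=CCC(C(=O)OCC(F)(F)F)C(=O)OCC(F)(F)F
F6 | step 8 | bis(2,2,2-trifluoroethyl) 2-(iodomethyl)-2-(3-methylbut-2-enyl)propanedioate | CC(C)=CCC(CI)(C(=O)OCC(F)(F)F)C(=O)OCC(F)(F)F
F7 | step 8 | 2,2,2-trifluoroethyl (3aS,5R,6aS)-1,1,3a-trimethyl-5-(3-methylbut-2-enyl)-3,4-dioxohexahydro-1H-cyclopenta[c]furan-5-carboxylate | CC(C)=CC[C@]1(C[C@@H]2C(C)(C)OC(=O)[C@]2(C)C1=O)C(=O)OCC(F)(F)F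
F8 | step 8 | 2,2,2-trifluoroethyl (3aS,5R,6aS)-5-[(2S,3S)-3-hydroxy-5-methyl-4-oxo-2-(prop-1-en-2-yl)hexyl]-1,1,3a-trimethyl-3,4-dioxohexahydro-1H-cyclopenta[c]furan-5-carboxylate | C=C(C)[C@@H]([C@H](O)C(=O)C(C)C)C[C@]1(C[C@@H]2C(C)(C)OC(=O)[C@]2(C)C1=O)C(=O)OCC(F)(F)F
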